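The route rests on one disconnection: the C3–O and C6–O bonds, cis to each other across the C4=C5 alkene of the six-membered ring, are traced back to a single O–O bridge. The key step exploits this cis-1,4 pattern: one photooxygenation of a spiro-epoxy cyclohexadiene forms both bonds, a dioxabicyclo[2.2.2]octene ring and the C3 and C6 stereocentres, on the face opposite the C1 and C2 oxygens. Its precursor is an enantiopure 1-oxaspiro[2.5]octa-5,7-diene from salicyl alcohol, in which C1 already holds oxygen and C7. The C2 oxygen is carried as a 4-methoxybenzyl ether, because an ester there could shift to the C3 or C7 alkoxide during the later epoxide migration; the acetate is added last.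

Key step: step 4

Locants used for every compound (those of the target): C1 is the quaternary carbon bearing oxygen and C7, C2 the neighbouring carbinol carbon, C3 to C6 the remaining ring carbons (diene C3=C4–C5=C6, later alkene C4=C5), C7 the exocyclic CH2. "Upper face" is the face of the C2 oxygen when C1 to C6 run clockwise.

Assumption: the lipase is taken to show the usual large/medium preference for secondary alcohols, with the spiro carbon C1 as the large group, so that the (4R)-alcohol is the enantiomer that is acetylated.

Step 1
Reactants: 1 2-hydroxybenzyl alcohol (salicyl alcohol)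
Product: 3 racemic cis-1-oxaspiro[2.5]octa-5,7-dien-4-ol, via spiro-epoxy dienone 2 (not isolated)
Conditions: NaIO4, H2O/CH2Cl2, 0 °C; cold organic layer run into NaBH4, CeCl3·7H2O, MeOH, −78 °C; NaHCO3 work-up, Et3N-deactivated silica
Reagents that add atoms: none
Why: The Adler–Becker oxidation closes the spiro-epoxide from the hydroxymethyl oxygen onto its own ring carbon C1 and leaves the C2 ketone, and an immediate Luche 1,2-reduction of the cold, dilute dienone, which should outrun its Diels–Alder dimerization, is expected to deliver hydride anti to the polar C1–O bond (polar Felkin–Anh model), so that the new C2 hydroxyl lies on the face of the epoxide oxygen.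

Step 2
Reactants: 3 racemic cis-1-oxaspiro[2.5]octa-5,7-dien-4-ol; 4 vinyl acetate
Product: 5 (3S,4S)-1-oxaspiro[2.5]octa-5,7-dien-4-ol (the enantiomer left unreacted)
Conditions: Candida antarctica lipase B (immobilized), vinyl acetate, MTBE, solid NaHCO3, 20 °C, stopped just past half conversion; Et3N-deactivated silica
Reagents that add atoms: none
Why: Lipase-catalysed irreversible transesterification is a kinetic resolution in which the (4R)-enantiomer should be acetylated and removed by chromatography, so that the (3S,4S)-alcohol is left and gains enantiopurity as conversion passes one half, with no stereocentre formed or touched.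

Step 3
Reactants: 5 (3S,4S)-1-oxaspiro[2.5]octa-5,7-dien-4-ol; 6 4-methoxybenzyl chloride
Product: 7 (3S,4S)-4-[(4-methoxybenzyl)oxy]-1-oxaspiro[2.5]octa-5,7-diene
Conditions: NaH, 4-methoxybenzyl chloride, Bu4NI (cat.), THF/DMF, 0 °C
Reagents that add atoms: 4-methoxybenzyl chloride, COc1ccc(CCl)cc1
Why: Williamson etherification under basic conditions avoids the acid that would open the spiro-epoxide and rearomatize the ring, and the cis alkoxide cannot reach the rear of the C1–O bond, so the epoxide stays in place and both stereocentres are untouched.

Step 4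
Reactants: 7 (3S,4S)-4-[(4-methoxybenzyl)oxy]-1-oxaspiro[2.5]octa-5,7-diene; 8 dioxygen
Product: 9 6-[(4-methoxybenzyl)oxy]spiro[2,3-dioxabicyclo[2.2.2]oct-7-ene-5,2'-oxirane], O–O bridge from C3 to C6 on the lower face, C2 ether oxygen and spiro-epoxide oxygen on the upper face
Conditions: O2, 5,10,15,20-tetraphenylporphyrin (cat.), visible light, CH2Cl2, −78 °C; kept cold and used promptly
Reagents that add atoms: dioxygen, O=O
Why: Singlet oxygen, formed by energy transfer from the photoexcited porphyrin, adds suprafacially to the s-cis diene C3=C4–C5=C6 in a concerted [4+2] cycloaddition that makes the C3–O and C6–O bonds together and leaves the C4=C5 alkene. The closest known reaction type is the photooxygenation of cyclohexa-1,3-dienes with allylic oxygen substituents, which gives 2,3-dioxabicyclo[2.2.2]oct-5-enes anti to those substituents. The six-membered 1,2-dioxine ring closes by cycloaddition across the diene termini, so C3 and C6 must receive oxygen on the same face. Their configuration is controlled by C2 and the spiro centre C1: the ether oxygen and the epoxide oxygen both lie on the upper face and repel the electrophilic oxygen by lone pairs and bulk, so attack should come from the lower face. The step needs facial selectivity and [4+2] over the ene pathway; the first is secured by the two upper-face oxygens, the second by the ring-locked s-cis diene, while the low temperature and acid-free medium keep the spiro-epoxy diene from rearomatizing.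

Step 5
Reactants: 9 the endoperoxide of step 4
Product: 10 4-[(4-methoxybenzyl)oxy]-1-oxaspiro[2.5]oct-6-ene-5,8-diol, C3 and C6 hydroxyls on the lower face, ether oxygen and epoxide oxygen on the upper face
Conditions: thiourea, MeOH, 0 °C to rt
Reagents that add atoms: none
Why: Thiourea reduces the O–O bond of bicyclic endoperoxides by attack of sulfur on oxygen under neutral conditions, so both C–O bonds keep their configuration and the cis-1,4-enediol should result without disturbing the epoxide, the alkene or the ether.

Step 6
Reactants: 10 the cis-enediol of step 5; 11 benzoyl chloride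
Product: 13 1-(benzoyloxymethyl)-2-[(4-methoxybenzyl)oxy]-7-oxabicyclo[4.1.0]hept-4-en-3-yl benzoate, via rearranged epoxy diol 12 (not isolated)
Conditions: NaH (2.2 equiv), THF, 0 °C to rt; then BzCl (2.5 equiv), 0 °C
Reagents that add atoms: benzoyl chloride, O=C(Cl)c1ccccc1
Why: In a Payne rearrangement the C6 alkoxide, anti to the spiro C1–O bond, displaces it in a 3-exo-tet substitution with inversion at C1, which moves the epoxide into the ring on the lower face and frees the primary C7 alkoxide (favoured by the more substituted epoxide and the less hindered alkoxide), and benzoyl chloride then esterifies the C3 and C7 alkoxides, while the C2 ether can neither migrate nor let the epoxide walk on.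

Step 7
Reactants: 13 the dibenzoate of step 6
Product: 14 1-(benzoyloxymethyl)-2-hydroxy-7-oxabicyclo[4.1.0]hept-4-en-3-yl benzoate, epoxide oxygen and C3 benzoate on the lower face, C2 hydroxyl and C7 on the upper face
Conditions: 2,3-dichloro-5,6-dicyano-1,4-benzoquinone (DDQ), CH2Cl2/pH 7 phosphate buffer, 0 °C
Reagents that add atoms: none
Why: Oxidative cleavage of a 4-methoxybenzyl ether by DDQ runs through benzylic hydride abstraction and hydrolysis of the oxocarbenium ion in a buffered two-phase medium, which breaks only the benzylic C–O bond and so leaves the C2 configuration, the vinyl epoxide and both benzoates intact.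

Step 8
Reactants: 14 the C2 alcohol of step 7; 15 acetic anhydride
Product: 16 (1S,2S,3R,6S)-2-acetoxy-1-(benzoyloxymethyl)-7-oxabicyclo[4.1.0]hept-4-en-3-yl benzoate (target)
Conditions: Ac2O, pyridine, 4-(dimethylamino)pyridine (cat.), CH2Cl2, 0 °C
Reagents that add atoms: acetic anhydride, CC(=O)OC(C)=O
Why: Nucleophile-catalysed acyl transfer from acetic anhydride should esterify the C2 hydroxyl faster than a benzoyl group can shift under these weakly basic conditions, and no stereocentre is touched.

Compound list
1 | 2-hydroxybenzyl alcohol (salicyl alcohol) | OCc1ccccc1O | starting material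
2 | 1-oxaspiro[2.5]octa-5,7-dien-4-one, racemic | O=C1C=CC=CC12CO2 | intermediate
3 | racemic cis-1-oxaspiro[2.5]octa-5,7-dien-4-ol, (3S,4S) and (3R,4R), hydroxyl on the face of the epoxide oxygen | O[C@H]1C=CC=C[C@]12CO2.O[C@@H]1C=CC=C[C@@]12CO2 | intermediate
4 | vinyl acetate | C=COC(C)=O | starting material
5 | (3S,4S)-1-oxaspiro[2.5]octa-5,7-dien-4-ol | O[C@H]1C=CC=C[C@]12CO2 | intermediate
6 | 4-methoxybenzyl chloride | COc1ccc(CCl)cc1 | starting material
7 | (3S,4S)-4-[(4-methoxybenzyl)oxy]-1-oxaspiro[2.5]octa-5,7-diene | COc1ccc(CO[C@H]2C=CC=C[C@]23CO3)cc1 | intermediate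
8 | dioxygen | O=O | starting material
9 | 6-[(4-methoxybenzyl)oxy]spiro[2,3-dioxabicyclo[2.2.2]oct-7-ene-5,2'-oxirane]; O–O bridge C3 to C6 on the lower face, C2 ether oxygen and spiro-epoxide oxygen on the upper face | COc1ccc(CO[C@H]2[C@H]3C=C[C@H](OO3)[C@]24CO4)cc1 | intermediate
10 | 4-[(4-methoxybenzyl)oxy]-1-oxaspiro[2.5]oct-6-ene-5,8-diol; C3 and C6 hydroxyls on the lower face, ether and epoxide oxygens on the upper face | COc1ccc(CO[C@H]2[C@H](O)C=C[C@H](O)[C@]23CO3)cc1 | intermediate
11 | benzoyl chloride | O=C(Cl)c1ccccc1 | starting material
12 | {3-hydroxy-2-[(4-methoxybenzyl)oxy]-7-oxabicyclo[4.1.0]hept-4-en-1-yl}methanol; epoxide oxygen and C3 hydroxyl on the lower face, C2 ether and C7 on the upper face (formed as its disodium alkoxide) | COc1ccc(CO[C@H]2[C@H](O)C=C[C@@H]3O[C@@]32CO)cc1 | intermediate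
13 | 1-(benzoyloxymethyl)-2-[(4-methoxybenzyl)oxy]-7-oxabicyclo[4.1.0]hept-4-en-3-yl benzoate; same configuration as 12 | COc1ccc(CO[C@H]2[C@H](OC(=O)c3ccccc3)C=C[C@@H]3O[C@@]32COC(=O)c2ccccc2)cc1 | intermediate
14 | 1-(benzoyloxymethyl)-2-hydroxy-7-oxabicyclo[4.1.0]hept-4-en-3-yl benzoate; same configuration as 12 | O[C@H]1[C@H](OC(=O)c2ccccc2)C=C[C@@H]2O[C@@]21COC(=O)c1ccccc1 | intermediate
15 | acetic anhydride | CC(=O)OC(C)=O | starting material
16 | (1S,2S,3R,6S)-2-acetoxy-1-(benzoyloxymethyl)-7-oxabicyclo[4.1.0]hept-4-en-3-yl benzoate | CC(=O)O[C@H]1[C@H](OC(=O)c2ccccc2)C=C[C@@H]2O[C@@]21COC(=O)c1ccccc1 | target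

Total step count: 8. Longest linear sequence: 8 steps (1 to 16).

Steps most likely to fail

Step 4 (key step). The cycloaddition may lose facial control, because a benzylic ether is only a modest shield and the epoxide CH2 sits on the lower face. Hydrogen abstraction at C2 (ene pathway) or opening of the spiro-epoxide with rearomatization may also compete. The fallback moves facial control to a bulky silyl group and sets out from 5. Silylation (tert-butyldiphenylsilyl chloride, imidazole, DMF, 0 °C) would give (3S,4S)-4-[(tert-butyldiphenylsilyl)oxy]-1-oxaspiro[2.5]octa-5,7-diene F1, whose upper face is blocked far more strongly. Photooxygenation as in step 4 would give the silyl endoperoxide F2, and thiourea the silyl cis-enediol F3. NaH followed by benzoyl chloride would pass through the rearranged silyl epoxy diol F4 to the silyl dibenzoate F5; the bulky silyl group should be slow to move between oxygens here. Fluoride buffered with acetic acid (Bu4NF, AcOH, THF, 0 °C) would then free the C2 hydroxyl and bring the material back to the route at 14.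

Step 1. The dienone may dimerize before it is reduced, and hydride may add to the carbonyl face that leaves the hydroxyl trans to the epoxide oxygen. The fallback corrects the configuration afterwards and sets out from 1. The same oxidation and reduction would then deliver mainly racemic trans-1-oxaspiro[2.5]octa-5,7-dien-4-ol F6. Mitsunobu inversion at C2 (benzoic acid, PPh3, diisopropyl azodicarboxylate, THF, 0 °C) would give racemic cis-1-oxaspiro[2.5]octa-5,7-dien-4-yl benzoate F7, and methanolysis (K2CO3, MeOH, 0 °C) would return the route to 3.

Step 6. The epoxide shift may lag behind acylation, so that benzoyl chloride traps the unrearranged C6 alkoxide, or the dialkoxide may attack the newly formed vinyl epoxide. The fallback takes the two events apart and lets the shift run under equilibrium control with no acylating agent present. It sets out from 10: classical protic Payne conditions (0.5 M NaOH, t-BuOH/H2O, 20 °C) would give the rearranged diol 12 as an isolated compound, with unrearranged 10 returned to the equilibration. Benzoylation under amine conditions (BzCl, pyridine, 4-(dimethylamino)pyridine, CH2Cl2, 0 °C) would then reach 13. No new compound arises on this path.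

Further compounds
F1 | step 4 | (3S,4S)-4-[(tert-butyldiphenylsilyl)oxy]-1-oxaspiro[2.5]octa-5,7-diene | CC(C)(C)[Si](O[C@H]1C=CC=C[C@]12CO2)(c1ccccc1)c1ccccc1
F2 | step 4 | silyl endoperoxide, 6-[(tert-butyldiphenylsilyl)oxy]spiro[2,3-dioxabicyclo[2.2.2]oct-7-ene-5,2'-oxirane], O–O bridge on the lower face | CC(C)(C)[Si](O[C@H]1[C@H]2C=C[C@H](OO2)[C@]13CO3)(c1ccccc1)c1ccccc1
F3 | step 4 | silyl cis-enediol, 4-[(tert-butyldiphenylsilyl)oxy]-1-oxaspiro[2.5]oct-6-ene-5,8-diol | CC(C)(C)[Si](O[C@H]1[C@H](O)C=C[C@H](O)[C@]12CO2)(c1ccccc1)c1ccccc1
F4 | step 4 | rearranged silyl epoxy diol, {2-[(tert-butyldiphenylsilyl)oxy]-3-hydroxy-7-oxabicyclo[4.1.0]hept-4-en-1-yl}methanol (not isolated) | CC(C)(C)[Si](O[C@H]1[C@H](O)C=C[C@@H]2O[C@@]21CO)(c1ccccc1)c1ccccc1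
F5 | step 4 | silyl dibenzoate, 1-(benzoyloxymethyl)-2-[(tert-butyldiphenylsilyl)oxy]-7-oxabicyclo[4.1.0]hept-4-en-3-yl benzoate | CC(C)(C)[Si](O[C@H]1[C@H](OC(=O)c2ccccc2)C=C[C@@H]2O[C@@]21COC(=O)c1ccccc1)(c1ccccc1)c1ccccc1
F6 | step 1 | racemic trans-1-oxaspiro[2.5]octa-5,7-dien-4-ol | O[C@@H]1C=CC=C[C@]12CO2.O[C@H]1C=CC=C[C@@]12CO2
F7 | step 1 | racemic cis-1-oxaspiro[2.5]octa-5,7-dien-4-yl benzoate | O=C(O[C@H]1C=CC=C[C@]12CO2)c1ccccc1.O=C(O[C@@H]1C=CC=C[C@@]12CO2)c1ccccc1
F0 | step 6 | none | none
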